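**Numbering convention.** Flavone numbering is used for the target and for compounds 13 to 17 (O1, C2, C3, C4, C4a, C5 to C8, C8a). Benzofuran numbering is used for 9 and 10.

## Analysis of the target

The target is a flavone: a benzo ring A fused to a γ-pyranone ring C (O1, C2, C3, C4, C4a, C8a), with an unsubstituted phenyl ring B on C2. Ring A is fully substituted, with a free hydroxyl at C5 and methyl ethers at C6, C7 and C8, and ring C carries a fifth oxygen, a methyl ether, at C3. The molecule is flat and has no stereocentre, so the problem is one of constitution: five oxygens sit on contiguous carbons and only the one at C5 may stay unmethylated. The C5 hydroxyl is hydrogen-bonded to the C4 carbonyl, and this peri relationship is the handle by which one of five methyl ethers can be cleaved at the end. The sensitive parts are the pyranone, whose C2 accepts hard nucleophiles with opening of ring C, and the electron-rich ring A, which oxidises easily once a free phenol is present. The difficulty lies in the hexasubstituted ring A, which rules out late aromatic substitution, and in the fully substituted C2=C3 bond, whose C3 oxygen is awkward to add to a finished flavone. The strategy rests on C3: it is a single carbon between C2 (bonded to O1 and phenyl) and the C4 carbonyl and bears only a heteroatom. Ring C can therefore be read as the five-membered ring of a 2-phenylbenzofuran-3-one into which one halocarbene carbon has been inserted between the old C2 and the carbonyl carbon.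

## Retrosynthetic reasoning

**17 to 15.** The last bond changed is the O–CH3 bond at C5. Carrying five identical methyl ethers through the route avoids any protecting-group differentiation on ring A. The forward reaction must cleave one ether out of five, and a boron trihalide bound between the C4 carbonyl and O5 (chelate 16) can do this because only the C5 ether lies peri to the carbonyl.

**15 to 14.** The C3–O bond is cut next, leaving a C3–Br bond. The gain is that the C3 substituent is traced to a halide, which is what a dihalocarbene insertion leaves behind. The forward reaction is a palladium-catalysed C–O coupling at an activated sp2 C–Br bond, and it must not let an alkoxide open the pyranone.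

**14 to 10 and 11 (key disconnection).** The C2–C3 and C3–C4 bonds are cut and C3 is removed with its bromine as the carbene carbon supplied by 11. Rejoining C2 to C4 leaves the silyl enol ether 10 of a benzofuranone. This is the best place to cut because the other bonds of ring C (O1–C2, O1–C8a, C4–C4a) then sit in a five-membered ring that is easy to make with unambiguous regiochemistry, and because C3 arrives already carrying a leaving group. The forward reaction must add the carbene to the furan C2=C3 bond (adduct 12), open the fused cyclopropane to the six-membered cation 13 and lose the silyl group.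

**10 to 9.** The O–Si bond is cut. The silyl ether fixes the ketone 9 as its electron-rich aromatic enol form, which a carbene can attack and whose oxygen can later push the ring opening.

**9 to 8.** The aryl–carbonyl bond (C3–C3a of 9, later C4–C4a) is cut. The arene of 8 has one unsubstituted carbon, ortho to the ether oxygen, so a Friedel–Crafts closure has no regiochemical choice.

**8 to 7 to 5 and 6.** The acid is traced to its methyl ester 7, and the ether bond between the phenol oxygen and the benzylic carbon (later O1–C2) is cut. This joins ring A to the carbon that carries ring B by a simple SN2 reaction of the phenol 5 with the bromo ester 6.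

**5 to 3 to 1.** The phenolic C–O bond is traced through the formate 4 to the formyl group of 3 by an aryl-migrating oxidation. The formyl C–C bond is traced through the iminium salt 2 to 1. The two free positions of 1 are equivalent, so all four ring A oxygens are bought in one symmetrical arene and the fifth is installed without isomers.

## Alternatives that were turned down

**Alternative 1:** Ring C is cut at C4–C4a, C3–C4 and O1–C2. C4 becomes carbon monoxide A4, C2 and C3 become phenylacetylene A3, and ring A with O1 becomes 2-iodo-3,4,5,6-tetramethoxyphenol A2, which is one iodination away from 5.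
- Forward key step: a phosphine-ligated divalent palladium chloride precatalyst and a secondary amine would insert A4 into the aryl–iodine bond of A2 and couple the acyl palladium with A3. The amine would add to the resulting ynone, and the phenol oxygen would close the six-membered ring to give 5,6,7,8-tetramethoxyflavone A1.
- For it: the annulation is convergent, all three components are simple, and the reaction type has close precedent on iodophenols. From 5 it needs about five operations to the target, against seven for the chosen route, so it is shorter and its key step is better precedented.
- Against it: C3 arrives as C–H. Its oxygen must then be installed on the finished, base-sensitive pyranone by deprotonation and oxidation or by epoxidation, followed by methylation to reach 15. The iodide of A2 sits between a hydroxyl and a methoxy group on an electron-rich hexasubstituted ring, which slows oxidative addition. Five-membered closure of the ynone (aurone) and non-carbonylative coupling to a benzofuran are mechanistically open side paths. A toxic gas under pressure is needed.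
- Comparison: the chosen strategy gives up two steps and some precedent. In return, ring C cannot form in the wrong size, because O1–C2 and C4–C4a are fixed beforehand by an SN2 reaction and a closure at the only free carbon. The ring-forming step also delivers C3 already functionalised.

**Alternative 2:** Ring A is cut at C4a–C5 and C8–C8a. Its four carbons C5 to C8 come from dimethyl squarate A7, and ring C comes from 3-methoxy-2-phenyl-4H-pyran-4-one A8.
- Forward key step: A8 metallated at C6 would add to one carbonyl of A7 to give the adduct 4-hydroxy-2,3-dimethoxy-4-(5-methoxy-4-oxo-6-phenyl-4H-pyran-2-yl)cyclobut-2-en-1-one A6. Heating A6 would open the four-membered ring to a dienylketene, which would close onto the pyranone C–H (Moore cyclisation) and tautomerise to 5,8-dihydroxy-3,6,7-trimethoxyflavone A5.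
- For it: the two hydroxyls of A5 are already differentiated, since the C5 hydroxyl is chelated and the C8 hydroxyl is not. One selective methylation at O8 would give 17 with no demethylation and no palladium step, so its end game is stronger than that of the chosen route.
- Against it: A8 is not a stock compound and needs its own synthesis. A 4-pyranone must be metallated regioselectively at C6 without nucleophilic opening. The electrocyclisation has to engage a pyranone double bond. A5 is a para-hydroquinone on an electron-rich ring and oxidises readily to the quinone. Counting the preparation of A8, the route is longer.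
- Comparison: the chosen strategy offers a cheap arene that already holds all four ring A oxygens, no organometallic pyranone, and a linear sequence of simple steps before its one uncertain step.

**Alternative 3:** Ring C is cut at O1–C8a and C4–C4a. Ring A becomes the symmetric aryne released from 3,4,5,6-tetramethoxy-2-(trimethylsilyl)phenyl trifluoromethanesulfonate A10, and O1, C2, C3 and C4 come from methyl 2-methoxy-3-oxo-3-phenylpropanoate A11.
- Forward key step: fluoride would trigger the aryne, the ketone enolate oxygen of A11 would add to it, and the aryl anion would attack the ester carbonyl to close ring C and give 3,5,6,7,8-pentamethoxyflavone A9, which is identical with 15.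
- For it: the aryne is symmetric, so there is no regiochemical question, and the product is one demethylation from the target. On paper this is the most convergent plan and is at least as short as the chosen one.
- Against it: enolates of β-keto esters normally attack arynes through carbon and then undergo acyl–alkyl insertion. The oxygen attack needed here is the disfavoured mode, and nothing in A11 enforces it. A10 is a hexasubstituted arene that takes several steps from 5 (halogenation, silyl migration, triflation).
- Comparison: the chosen strategy offers a ring C in which the O1–C2 and C4–C4a connections are never in doubt, so that the only open question is whether the carbene adds, not which constitution results.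

Key step: step 7

## Route

Remark on the chemistry: 6, 7, 8 and 9 are used as racemates, because their only stereocentre becomes the sp2 carbon C2 of 10.

Step 1
Reactants: 1 1,2,3,4-tetramethoxybenzene
Product: 3 2,3,4,5-tetramethoxybenzaldehyde, via iminium chloride 2 (not isolated)
Conditions: POCl3, DMF, 0 → 80 °C; then ice water
Reagents that add atoms: N,N-dimethylformamide CN(C)C=O; water O
Why: Vilsmeier–Haack formylation: the chloroiminium ion made from DMF and POCl3 attacks one of the two equivalent free positions of 1 (ortho and para to methoxy groups), the iminium group of 2 deactivates the ring against a second attack, and water hydrolyses 2 to the aldehyde.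

Step 2
Reactants: 3 2,3,4,5-tetramethoxybenzaldehyde
Product: 5 2,3,4,5-tetramethoxyphenol, via aryl formate 4 (not isolated)
Conditions: 30% H2O2, H2SO4 (cat.), MeOH, rt
Reagents that add atoms: hydrogen peroxide OO
Why: Acid-catalysed Dakin oxidation (a Baeyer–Villiger-type aryl shift): the electron-rich aryl group migrates from carbon to oxygen in the peroxide adduct of 3 to give the formate 4, which methanol cleaves in the same pot to the phenol.

Step 3
Reactants: 5 2,3,4,5-tetramethoxyphenol; 6 methyl 2-bromo-2-phenylacetate (racemic)
Product: 7 methyl 2-phenyl-2-(2,3,4,5-tetramethoxyphenoxy)acetate (racemic)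
Conditions: K2CO3, acetone, reflux
Reagents that add atoms: none
Why: Williamson ether synthesis: the phenoxide of 5 displaces the activated secondary benzylic bromide of 6 by SN2; 6 has no β-hydrogen, so elimination cannot compete.

Step 4
Reactants: 7 methyl 2-phenyl-2-(2,3,4,5-tetramethoxyphenoxy)acetate
Product: 8 2-phenyl-2-(2,3,4,5-tetramethoxyphenoxy)acetic acid (racemic)
Conditions: LiOH, THF/H2O, rt; then 1 M HCl
Reagents that add atoms: lithium hydroxide [Li+].[OH-]
Why: Saponification by acyl–oxygen cleavage; the aryl ether and the methyl ethers are inert to hydroxide and the acid is freed on acidification.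

Step 5
Reactants: 8 2-phenyl-2-(2,3,4,5-tetramethoxyphenoxy)acetic acid
Product: 9 4,5,6,7-tetramethoxy-2-phenylbenzofuran-3(2H)-one (racemic)
Conditions: P2O5/MeSO3H (1:10 w/w), rt
Reagents that add atoms: none
Why: Intramolecular Friedel–Crafts acylation: the acylium equivalent formed from 8 attacks the single unsubstituted ring carbon, which is ortho to the ether oxygen, so only the five-membered ketone can form; aryl methyl ethers survive this acid at room temperature.

Step 6
Reactants: 9 4,5,6,7-tetramethoxy-2-phenylbenzofuran-3(2H)-one
Product: 10 3-(tert-butyldimethylsilyloxy)-4,5,6,7-tetramethoxy-2-phenylbenzofuran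
Conditions: TBSOTf, Et3N, CH2Cl2, 0 °C, argon
Reagents that add atoms: tert-butyldimethylsilyl trifluoromethanesulfonate CC(C)(C)[Si](C)(C)OS(=O)(=O)C(F)(F)F
Why: O-Silylation of an enolisable ketone with a silyl triflate and an amine base: deprotonation at the doubly activated C2 and silylation on oxygen give the aromatic 3-silyloxybenzofuran, so C-silylation does not compete; air is excluded because the enol form of 9 autoxidises at C2.

Step 7
Reactants: 10 3-(tert-butyldimethylsilyloxy)-4,5,6,7-tetramethoxy-2-phenylbenzofuran; 11 bromoform
Product: 14 3-bromo-5,6,7,8-tetramethoxyflavone, via dibromocyclopropane adduct 12 (not isolated), via 3-bromo-4-silyloxyflavylium bromide 13 (not isolated)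
Conditions: KOtBu, hexane/toluene, −20 °C → rt (slow addition of 11)
Reagents that add atoms: none
Why: KOtBu deprotonates 11 and the tribromomethyl anion loses bromide to give singlet dibromocarbene, an electrophile that adds in a concerted, suprafacial (2+1) fashion to the most electron-rich π bond present, the doubly oxygenated C2=C3 bond of 10, to give the cis-fused adduct 12. In 12 the bromide that lies endo to the five-membered ring ionises while the fusion bond opens in a disrotatory two-electron electrocyclic sense, pushed by the lone pairs of both the ring oxygen and the silyloxy oxygen, so that the aromatic flavylium salt 13 results. Bromide (or tert-butoxide) then removes the silyl group from the C4 oxygen and leaves the pyranone 14. Ring C is therefore not closed by an exo or endo cyclisation: the three-membered ring closes by cheletropic addition, and the six-membered ring arises when the bond shared by the three- and five-membered rings is cut, which leaves C2–C3 and C3–C4 as the two new skeletal bonds. The closest known reactions are the dihalocarbene ring enlargement of cyclic silyl enol ethers to 2-halo enones and the dihalocarbene ring expansion of indenes and benzofurans. The two stereocentres of 12 are cis by necessity and both become sp2, so no stereocentre has to be controlled. The chemoselectivity needed, attack at the furan bond and not at an arene, is secured by the two oxygen donors on that bond, by ring A having no free position and by the low reactivity of the plain phenyl ring. The direction of opening is secured because only cleavage of the fusion bond gives a cation stabilised by both oxygens.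

Step 8
Reactants: 14 3-bromo-5,6,7,8-tetramethoxyflavone
Product: 15 3,5,6,7,8-pentamethoxyflavone
Conditions: [Pd(allyl)Cl]2 (cat.), tBuBrettPhos (cat.), Cs2CO3, MeOH (5 equiv), toluene, 70 °C
Reagents that add atoms: methanol CO
Why: Palladium-catalysed C–O cross-coupling (Buchwald–Hartwig etherification): zerovalent palladium inserts into the activated C3–Br bond, methoxide formed by Cs2CO3 replaces bromide on palladium, and the bulky biaryl phosphine forces C–O reductive elimination ahead of β-hydride elimination. The weak carbonate base and the small excess of methanol keep the pyranone closed.

Step 9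
Reactants: 15 3,5,6,7,8-pentamethoxyflavone
Product: 17 5-hydroxy-3,6,7,8-tetramethoxyflavone (target), via dichloroboron chelate 16 (not isolated)
Conditions: BCl3 (1.2 equiv), CH2Cl2, −78 → 0 °C; then H2O/MeOH
Reagents that add atoms: none
Why: Chelation-controlled ether cleavage: BCl3 binds the C4 carbonyl oxygen and O5 in a six-membered chelate and chloride removes the C5 methyl group by SN2 to give 16, which the aqueous work-up hydrolyses. The C3 ether could only form a more strained five-membered chelate and the C6, C7 and C8 ethers none, so a small excess of BCl3 at low temperature should touch only the C5 ether.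

## Compound list

1 | 1,2,3,4-tetramethoxybenzene | COc1ccc(OC)c(OC)c1OC | starting material
2 | N,N-dimethyl-1-(2,3,4,5-tetramethoxyphenyl)methaniminium chloride | COc1cc(C=[N+](C)C)c(OC)c(OC)c1OC.[Cl-] | intermediate (not isolated)
3 | 2,3,4,5-tetramethoxybenzaldehyde | COc1cc(C=O)c(OC)c(OC)c1OC | intermediate
4 | 2,3,4,5-tetramethoxyphenyl formate | COc1cc(OC=O)c(OC)c(OC)c1OC | intermediate (not isolated)
5 | 2,3,4,5-tetramethoxyphenol | COc1cc(O)c(OC)c(OC)c1OC | intermediate
6 | methyl 2-bromo-2-phenylacetate (racemic) | COC(=O)C(Br)c1ccccc1 | starting material
7 | methyl 2-phenyl-2-(2,3,4,5-tetramethoxyphenoxy)acetate (racemic) | COC(=O)C(Oc1cc(OC)c(OC)c(OC)c1OC)c1ccccc1 | intermediate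
8 | 2-phenyl-2-(2,3,4,5-tetramethoxyphenoxy)acetic acid (racemic) | OC(=O)C(Oc1cc(OC)c(OC)c(OC)c1OC)c1ccccc1 | intermediate
9 | 4,5,6,7-tetramethoxy-2-phenylbenzofuran-3(2H)-one (racemic) | COc1c(OC)c(OC)c2c(c1OC)OC(c1ccccc1)C2=O | intermediate
10 | 3-(tert-butyldimethylsilyloxy)-4,5,6,7-tetramethoxy-2-phenylbenzofuran | COc1c(OC)c(OC)c2c(O[Si](C)(C)C(C)(C)C)c(-c3ccccc3)oc2c1OC | intermediate
11 | bromoform | BrC(Br)Br | starting material
12 | 1,1-dibromo-6b-(tert-butyldimethylsilyloxy)-3,4,5,6-tetramethoxy-1a-phenyl-1a,6b-dihydro-1H-cyclopropa[b]benzofuran (racemic, cis ring fusion) | COc1c(OC)c(OC)c2c(c1OC)OC1(c3ccccc3)C(Br)(Br)C21O[Si](C)(C)C(C)(C)C | intermediate (not isolated)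
13 | 3-bromo-4-(tert-butyldimethylsilyloxy)-5,6,7,8-tetramethoxy-2-phenylchromenylium bromide | COc1c(OC)c(OC)c2c(O[Si](C)(C)C(C)(C)C)c(Br)c(-c3ccccc3)[o+]c2c1OC.[Br-] | intermediate (not isolated)
14 | 3-bromo-5,6,7,8-tetramethoxyflavone | COc1c(OC)c(OC)c2c(=O)c(Br)c(-c3ccccc3)oc2c1OC | intermediate
15 | 3,5,6,7,8-pentamethoxyflavone | COc1c(OC)c(OC)c2c(=O)c(OC)c(-c3ccccc3)oc2c1OC | intermediate
16 | dichloro[(3,6,7,8-tetramethoxy-4-oxo-2-phenyl-4H-chromen-5-yl)oxy]borane (chelated to the C4 carbonyl) | COc1c(OC)c(OB(Cl)Cl)c2c(=O)c(OC)c(-c3ccccc3)oc2c1OC | intermediate (not isolated)
17 | 5-hydroxy-3,6,7,8-tetramethoxyflavone | COc1c(OC)c(O)c2c(=O)c(OC)c(-c3ccccc3)oc2c1OC | target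

## Step count and least certain steps

Total step count: 9. Longest linear sequence: 9 steps (1 to 17); 6 and 11 are purchased and enter in steps 3 and 7.

**Step 7 (key step).**
- What may go wrong: the cycloaddition may be slow, because the enol ether bond is tetrasubstituted and crowded by the phenyl group, the bulky silyl ether and the peri methoxy group, so that the carbene is used up by tert-butoxide and tert-butanol. Tert-butoxide may also remove the silyl group early, after which the enolate would be alkylated at C2 instead of being cyclopropanated. Excess base may add to C2 of the product and open ring C.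
- Fallback (from 10, back to the route at 14): the carbon is inserted as a methylene and the halogen is added afterwards.
  - Cyclopropanation of 10 with Et2Zn and CH2I2 (Furukawa variant of the Simmons–Smith reaction) would give 6b-(tert-butyldimethylsilyloxy)-3,4,5,6-tetramethoxy-1a-phenyl-1a,6b-dihydro-1H-cyclopropa[b]benzofuran F1.
  - Oxidation of F1 with FeCl3 in DMF (Ito–Saegusa ring enlargement) would cleave the fusion bond to 2-chloro-5,6,7,8-tetramethoxy-2-phenylchroman-4-one F2.
  - NaOAc in MeOH would dehydrochlorinate F2 to 5,6,7,8-tetramethoxyflavone F3 (the same compound as A1).
  - Bromination of F3 at C3 (Bu4NBr, PhI(OAc)2, CH2Cl2) would give 14. C3 is the only nucleophilic carbon left, since ring A has no free position.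

**Step 8.**
- What may go wrong: β-hydride elimination from the palladium methoxide, leading to hydrodebromination; slow C–O reductive elimination at a carbon flanked by a carbonyl and a phenyl-bearing carbon; and attack of methoxide at C2 with opening of the pyranone. I know of no direct precedent for a palladium-catalysed C–O coupling at C3 of a 3-bromoflavone; the reaction type is established for aryl and heteroaryl bromides.
- Fallback (from 14, back to the route at 15): the oxygen is introduced through a carbanion instead of a palladium alkoxide.
  - Bromine–magnesium exchange with iPrMgCl·LiCl in THF at −40 °C would give 3-(chloromagnesio)-5,6,7,8-tetramethoxyflavone F4.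
  - Trapping with B(OMe)3 would give dimethyl (5,6,7,8-tetramethoxy-4-oxo-2-phenyl-4H-chromen-3-yl)boronate F5.
  - Oxidation in the same flask with H2O2/AcOH would give 3-hydroxy-5,6,7,8-tetramethoxyflavone F6. This parallels the C3 hydroxylation of flavones through C3 metallation, borate formation and peroxide oxidation.
  - Methylation of F6 (MeI, K2CO3, acetone) would give 15.

**Step 5.**
- What may go wrong: loss of CO from the acylium ion, which is flanked by an aryloxy and a phenyl group and can fragment to a stabilised oxocarbenium ion before it closes; acid-promoted self-condensation of the enolisable product.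
- Fallback (from 5, back to the route at 9): the aryl–carbonyl bond is made first and the O–C bond last.
  - Acylation of 5 at its only free carbon with phenylacetic acid in BF3·OEt2 at 80 °C would give 1-(2-hydroxy-3,4,5,6-tetramethoxyphenyl)-2-phenylethan-1-one F7.
  - α-Bromination (PhNMe3Br3, THF) would give 2-bromo-1-(2-hydroxy-3,4,5,6-tetramethoxyphenyl)-2-phenylethan-1-one F8; the ring cannot be brominated because it is fully substituted.
  - NaOAc in refluxing EtOH would close 9 by intramolecular O-alkylation (5-exo-tet).

**Step 9.**
- What may go wrong: over-demethylation, either at the C3 ether through the five-membered chelate with the C4 carbonyl or at the C6 ether once boron is held on O5.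
- Fallback (from 15, back to the route at 17): both chelating ethers are cleaved on purpose and one is put back.
  - Excess AlCl3 in MeCN at 60 °C would give 3,5-dihydroxy-6,7,8-trimethoxyflavone F9.
  - MeI (1 equiv) with K2CO3 in acetone at rt would methylate only the 3-hydroxyl and give 17, because the 5-hydroxyl is held by its strong hydrogen bond to the carbonyl and is the least reactive hydroxyl of a flavone towards alkylation.
  - This fallback does not answer cleavage at C6, which is controlled only by the amount of Lewis acid and the temperature.

## Further compounds

F1 | step 7 | 6b-(tert-butyldimethylsilyloxy)-3,4,5,6-tetramethoxy-1a-phenyl-1a,6b-dihydro-1H-cyclopropa[b]benzofuran (racemic) | COc1c(OC)c(OC)c2c(c1OC)OC1(c3ccccc3)CC21O[Si](C)(C)C(C)(C)C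
F2 | step 7 | 2-chloro-5,6,7,8-tetramethoxy-2-phenylchroman-4-one (racemic) | COc1c(OC)c(OC)c2c(c1OC)OC(Cl)(c1ccccc1)CC2=O
F3 | step 7 | 5,6,7,8-tetramethoxyflavone | COc1c(OC)c(OC)c2c(=O)cc(-c3ccccc3)oc2c1OC
F4 | step 8 | 3-(chloromagnesio)-5,6,7,8-tetramethoxyflavone | COc1c(OC)c(OC)c2c(=O)c([Mg]Cl)c(-c3ccccc3)oc2c1OC
F5 | step 8 | dimethyl (5,6,7,8-tetramethoxy-4-oxo-2-phenyl-4H-chromen-3-yl)boronate | COB(OC)c1c(-c2ccccc2)oc2c(OC)c(OC)c(OC)c(OC)c2c1=O
F6 | step 8 | 3-hydroxy-5,6,7,8-tetramethoxyflavone | COc1c(OC)c(OC)c2c(=O)c(O)c(-c3ccccc3)oc2c1OC
F7 | step 5 | 1-(2-hydroxy-3,4,5,6-tetramethoxyphenyl)-2-phenylethan-1-one | COc1c(O)c(C(=O)Cc2ccccc2)c(OC)c(OC)c1OC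
F8 | step 5 | 2-bromo-1-(2-hydroxy-3,4,5,6-tetramethoxyphenyl)-2-phenylethan-1-one (racemic) | COc1c(O)c(C(=O)C(Br)c2ccccc2)c(OC)c(OC)c1OC
F9 | step 9 | 3,5-dihydroxy-6,7,8-trimethoxyflavone | COc1c(OC)c(O)c2c(=O)c(O)c(-c3ccccc3)oc2c1OC
A1 | alternative 1 | 5,6,7,8-tetramethoxyflavone | COc1c(OC)c(OC)c2c(=O)cc(-c3ccccc3)oc2c1OC
A2 | alternative 1 | 2-iodo-3,4,5,6-tetramethoxyphenol | COc1c(O)c(I)c(OC)c(OC)c1OC
A3 | alternative 1 | phenylacetylene | C#Cc1ccccc1
A4 | alternative 1 | carbon monoxide | [C-]#[O+]
A5 | alternative 2 | 5,8-dihydroxy-3,6,7-trimethoxyflavone | COc1c(OC)c(O)c2c(=O)c(OC)c(-c3ccccc3)oc2c1O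
A6 | alternative 2 | 4-hydroxy-2,3-dimethoxy-4-(5-methoxy-4-oxo-6-phenyl-4H-pyran-2-yl)cyclobut-2-en-1-one (racemic) | COC1=C(OC)C(O)(c2cc(=O)c(OC)c(-c3ccccc3)o2)C1=O
A7 | alternative 2 | dimethyl squarate (3,4-dimethoxycyclobut-3-ene-1,2-dione) | COC1=C(OC)C(=O)C1=O
A8 | alternative 2 | 3-methoxy-2-phenyl-4H-pyran-4-one | COc1c(-c2ccccc2)occc1=O
A9 | alternative 3 | 3,5,6,7,8-pentamethoxyflavone | COc1c(OC)c(OC)c2c(=O)c(OC)c(-c3ccccc3)oc2c1OC
A10 | alternative 3 | 3,4,5,6-tetramethoxy-2-(trimethylsilyl)phenyl trifluoromethanesulfonate | COc1c(OC)c(OC)c([Si](C)(C)C)c(OS(=O)(=O)C(F)(F)F)c1OC
A11 | alternative 3 | methyl 2-methoxy-3-oxo-3-phenylpropanoate (racemic) | COC(=O)C(OC)C(=O)c1ccccc1
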